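## Retrosynthetic overview
1. Target 6 ⇒ bis-TBS ether 5 (buffered fluoride, last step).
2. 5 ⇒ styrenyl tertiary allylic alcohol 4. The key disconnection is the C1–O bond of the ketone: oxygen is placed on the finished carbon skeleton by a regioselective Wacker-type oxidation of C1=C2.
3. 4 ⇒ dibromide 2 + (R)-linalool 3 by a single Mizoroki–Heck coupling. Compound 3 supplies all ten side-chain carbons and the C3 stereocentre.
4. 2 ⇒ 2,5-dibromohydroquinone 1 (silylation).
5. No ring is formed. The only ring, the arene, is bought with both oxygens and the bromine in place.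

Assumption: commercial (R)-(−)-linalool 3 is used in a grade of at least 98 % ee (checked by chiral GC). C3 is never touched, so the ee of 6 equals that of the batch.

## Route

Step 1
Reactants: 1 2,5-dibromohydroquinone
Product: 2 1,4-dibromo-2,5-bis(tert-butyldimethylsilyloxy)benzene
Conditions: TBSCl (2.4 equiv), imidazole (5 equiv), DMF, rt, 12 h
Reagents that add atoms: tert-butyldimethylsilyl chloride, CC(C)(C)[Si](C)(C)Cl
Why: Imidazole-promoted O-silylation of two acidic phenols is routine, and it masks oxygens that would otherwise close onto the allylic carbinol (chromene formation) after step 2 or be oxidised in step 3.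

Step 2
Reactants: 2 1,4-dibromo-2,5-bis(tert-butyldimethylsilyloxy)benzene; 3 (R)-(−)-linalool
Product: 4 (1E,3R)-1-[4-bromo-2,5-bis(tert-butyldimethylsilyloxy)phenyl]-3,7-dimethylocta-1,6-dien-3-ol
Conditions: 2 (2.5 equiv), 3 (1.0 equiv), Pd2(dba)3 (2 mol %), [HP(t-Bu)3]BF4 (8 mol %), Cy2NMe (1.5 equiv), 1,4-dioxane, 50 °C, 16 h; surplus 2 recovered by chromatography
Reagents that add atoms: none
Why: In this Mizoroki–Heck reaction aryl–palladium adds to the unhindered vinyl terminus of 3 and the only syn β-hydrogen lies at C1 because C3 is fully substituted, so the E-styrene forms and cannot isomerise to a carbonyl compound, while the excess of symmetric 2 suppresses double coupling, the trisubstituted alkene is inert, and the R centre brought in by 3 is not involved.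

Step 3
Reactants: 4 (1E,3R)-1-[4-bromo-2,5-bis(tert-butyldimethylsilyloxy)phenyl]-3,7-dimethylocta-1,6-dien-3-ol
Product: 5 (3R)-1-[4-bromo-2,5-bis(tert-butyldimethylsilyloxy)phenyl]-3-hydroxy-3,7-dimethyloct-6-en-1-one
Conditions: Pd(Quinox)Cl2 (10 mol %; Quinox = 2-(4,5-dihydro-1,3-oxazol-2-yl)quinoline), AgSbF6 (25 mol %), 70 % aq. t-BuOOH (10 equiv), 2,6-di-tert-butyl-4-methylpyridine (30 mol %), CH2Cl2, 0 °C to rt, 24 h
Reagents that add atoms: tert-butyl hydroperoxide, CC(C)(C)OO
Why: Proposed new method: a peroxide-driven Wacker-type oxidation has not been shown on an aryl-conjugated internal alkene bearing a free, fully substituted allylic carbinol; cationic [Pd(Quinox)(OOt-Bu)]+ should bind only the 1,2-disubstituted C1=C2 alkene (the trisubstituted C6=C7 alkene is too hindered to coordinate), the C3–OH can hydrogen-bond to the bound peroxide and by its inductive pull disfavours positive charge at C2 while the ortho-siloxyaryl ring stabilises it at C1, so syn-peroxypalladation places oxygen on C1 and palladium on C2, and a 1,2-hydride shift from C1 to C2 with O–O heterolysis then releases ketone 5 and a Pd–Ot-Bu species that t-BuOOH recharges; palladium stays divalent throughout, so the C–Br bond never meets zerovalent palladium and no π-allyl ionisation of C3–O can begin, the hindered pyridine removes stray acid, and C3 is a spectator that keeps its R configuration; the closest known reaction type is the Pd(Quinox)/t-BuOOH Wacker-type oxidation of protected secondary allylic alcohols and of simple internal alkenes, in which the ketone forms distal to the allylic oxygen.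

Step 4
Reactants: 5 (3R)-1-[4-bromo-2,5-bis(tert-butyldimethylsilyloxy)phenyl]-3-hydroxy-3,7-dimethyloct-6-en-1-one
Product: 6 (3R)-1-(4-bromo-2,5-dihydroxyphenyl)-3-hydroxy-3,7-dimethyloct-6-en-1-one (target)
Conditions: TBAF (2.2 equiv), AcOH (2.5 equiv), THF, 0 °C, 20 min, argon; pH 6 phosphate buffer work-up
Reagents that add atoms: none
Why: Fluoride-mediated desilylation of aryl silyl ethers is complete within minutes at 0 °C, and the acetic acid buffer keeps phenoxide and alkoxide levels too low for retro-aldol cleavage, dehydration or chromanone closure, so C3 stays R.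

## Compound list
1 | 2,5-dibromohydroquinone (2,5-dibromobenzene-1,4-diol) | Oc1cc(Br)c(O)cc1Br | starting material
2 | 1,4-dibromo-2,5-bis(tert-butyldimethylsilyloxy)benzene | CC(C)(C)[Si](C)(C)Oc1cc(Br)c(O[Si](C)(C)C(C)(C)C)cc1Br | intermediate
3 | (R)-(−)-linalool, (3R)-3,7-dimethylocta-1,6-dien-3-ol | CC(C)=CCC[C@@](C)(O)C=C | starting material
4 | (1E,3R)-1-[4-bromo-2,5-bis(tert-butyldimethylsilyloxy)phenyl]-3,7-dimethylocta-1,6-dien-3-ol | CC(C)=CCC[C@@](C)(O)/C=C/c1cc(O[Si](C)(C)C(C)(C)C)c(Br)cc1O[Si](C)(C)C(C)(C)C | intermediate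
5 | (3R)-1-[4-bromo-2,5-bis(tert-butyldimethylsilyloxy)phenyl]-3-hydroxy-3,7-dimethyloct-6-en-1-one | CC(C)=CCC[C@@](C)(O)CC(=O)c1cc(O[Si](C)(C)C(C)(C)C)c(Br)cc1O[Si](C)(C)C(C)(C)C | intermediate
6 | (3R)-1-(4-bromo-2,5-dihydroxyphenyl)-3-hydroxy-3,7-dimethyloct-6-en-1-one | CC(C)=CCC[C@@](C)(O)CC(=O)c1cc(O)c(Br)cc1O | target

Total step count: 4. Longest linear sequence: 4 (1 → 2 → 4 → 5 → 6); 3 enters at step 2.

## Three steps most likely to fail

**Step 3 (the proposed new step).**
- Risks:
  - (a) The alkene sits between a quaternary carbon and an ortho-substituted arene and may bind palladium slowly.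
  - (b) Oxygen may be delivered to C2.
  - (c) Acid may ionise the tertiary styrenyl carbinol, causing racemisation, 1,3-transposition or diene formation.
- Fallback (known chemistry only): it sets out from 3 and 2, bypasses 4 and comes back at 5. Compound 3 is hydroborated at the vinyl group only with 9-BBN (2.2 equiv, THF, 0 °C to rt, then NaBO3·4H2O). This gives (R)-3,7-dimethyloct-6-ene-1,3-diol F1. Its primary alcohol is oxidised with TEMPO/PhI(OAc)2 (CH2Cl2, rt) to (R)-3-hydroxy-3,7-dimethyloct-6-enal F2. In parallel, 2 undergoes a single bromine–magnesium exchange with i-PrMgCl·LiCl (1.05 equiv, THF, rt) to [4-bromo-2,5-bis(tert-butyldimethylsilyloxy)phenyl]magnesium chloride F3. This reagent (2.2 equiv; the first equivalent only deprotonates the tertiary alcohol) is added to F2 at −40 °C. The product is (3R)-1-[4-bromo-2,5-bis(tert-butyldimethylsilyloxy)phenyl]-3,7-dimethyloct-6-ene-1,3-diol F4, a mixture of C1 epimers. MnO2 (CH2Cl2, rt) then oxidises only the benzylic secondary alcohol to 5.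

**Step 2.**
- Risks: double coupling of the symmetric dibromide, and sluggish oxidative addition of the electron-rich, ortho-siloxy bromide.
- Fallback: it sets out from 2 and comes back at 4. It replaces the statistical mono-coupling with an arene whose two halogens differ. The arylmagnesium chloride F3, made from 2 as above, is quenched with iodine (I2, THF, −20 °C) to 1-bromo-4-iodo-2,5-bis(tert-butyldimethylsilyloxy)benzene F5. A ligand-free Heck reaction with 3 (1.2 equiv; Pd(OAc)2 5 mol %, Bu4NCl, NaHCO3, DMF, 40 °C) then occurs only at the carbon–iodine bond and gives 4 without excess arene.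

**Step 4.**
- Risks: retro-aldol cleavage, dehydration followed by oxa-Michael closure to the chromanone, and air oxidation of the hydroquinone.
- Fallback: it sets out from 1 and comes back at 6. It swaps silicon–fluoride cleavage for a neutral enzymatic acyl transfer. Compound 1 is acetylated (Ac2O, pyridine, cat. DMAP, CH2Cl2, rt) to 2,5-dibromo-1,4-phenylene diacetate F6. This is carried through the conditions of step 2 to (1E,3R)-1-(2,5-diacetoxy-4-bromophenyl)-3,7-dimethylocta-1,6-dien-3-ol F7. The conditions of step 3 then give (3R)-1-(2,5-diacetoxy-4-bromophenyl)-3-hydroxy-3,7-dimethyloct-6-en-1-one F8. Both aryl acetates are removed by transesterification with n-BuOH over immobilised Candida antarctica lipase B (MTBE, 30 °C, argon), which gives 6.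

## Further compounds
F1 | step 3 | (R)-3,7-dimethyloct-6-ene-1,3-diol | CC(C)=CCC[C@@](C)(O)CCO
F2 | step 3 | (R)-3-hydroxy-3,7-dimethyloct-6-enal | CC(C)=CCC[C@@](C)(O)CC=O
F3 | step 3 | [4-bromo-2,5-bis(tert-butyldimethylsilyloxy)phenyl]magnesium chloride | CC(C)(C)[Si](C)(C)Oc1cc([Mg]Cl)c(O[Si](C)(C)C(C)(C)C)cc1Br
F4 | step 3 | (3R)-1-[4-bromo-2,5-bis(tert-butyldimethylsilyloxy)phenyl]-3,7-dimethyloct-6-ene-1,3-diol (C1 epimers) | CC(C)=CCC[C@@](C)(O)CC(O)c1cc(O[Si](C)(C)C(C)(C)C)c(Br)cc1O[Si](C)(C)C(C)(C)C
F5 | step 2 | 1-bromo-4-iodo-2,5-bis(tert-butyldimethylsilyloxy)benzene | CC(C)(C)[Si](C)(C)Oc1cc(I)c(O[Si](C)(C)C(C)(C)C)cc1Br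
F6 | step 4 | 2,5-dibromo-1,4-phenylene diacetate | CC(=O)Oc1cc(Br)c(OC(C)=O)cc1Br
F7 | step 4 | (1E,3R)-1-(2,5-diacetoxy-4-bromophenyl)-3,7-dimethylocta-1,6-dien-3-ol | CC(C)=CCC[C@@](C)(O)/C=C/c1cc(OC(C)=O)c(Br)cc1OC(C)=O
F8 | step 4 | (3R)-1-(2,5-diacetoxy-4-bromophenyl)-3-hydroxy-3,7-dimethyloct-6-en-1-one | CC(C)=CCC[C@@](C)(O)CC(=O)c1cc(OC(C)=O)c(Br)cc1OC(C)=O
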